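The constants stand for no real mixture, and the outcome is calculated.

The ratio to watch is the fork ratio: for one Q molecule, the chance per second of meeting G over that of meeting another Q.

    L ⇌ Q (K1 = 1.2, k1 = 4.50 × 10⁻⁴ s⁻¹)
    D → G (k2 = 3.76 × 10⁻⁴ s⁻¹)
    Q + G → Q.G (k3 = 0.00698 M⁻¹ s⁻¹)
    2 Q → Q2 (k4 = 0.00576 M⁻¹ s⁻¹)
    Q → Z (k5 = 1.26 × 10⁻⁵ s⁻¹)

| flask | L | D | time | remark |
|---|---|---|---|---|
| ash | 0.050 M (fed, over 10.0 h) | 0.950 equiv | 20 h | a stirred flask in which L is dosed at a steady rate over 10.0 h without added volume, worked up at 20 h |
| elm | 0.050 M | 0.950 equiv | 20 h | a closed flask charged with all of it at once and left for 20 h |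
| larch | 0.050 M | 0.950 equiv |  | a single well-mixed tank run continuously and read at steady state, 20 h in it on average |
| maple | 0.050 M | 0.950 equiv (fed, over 10.0 h) | 20 h | a stirred flask in which D is dosed at a steady rate over 10.0 h without added volume, worked up at 20 h |

- the set-up with the highest amount of Q.G at the outlet or at the end, in percent of the L put in ("none" if the first two lie within 2 percentage points) (ash / elm / larch / maple / none)
- amount of Q.G at the outlet or at the end, in percent of the L put in, ash
- amount of Q.G at the outlet or at the end, in percent of the L put in, elm
- amount of Q.G at the outlet or at the end, in percent of the L put in, larch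
- amount of Q.G at the outlet or at the end, in percent of the L put in, maple

- in percentages every species weighs as the L in it: one Q2 counts as two
- two of one species on the left: rate k times its square, two consumed each time
- the stated concentrations are those of everything mixed, before any reaction; amounts are the same in each set-up
- the feed brings no volume worth counting
- run time (ash): 20 h

- The fork ratio r is the rate constant to Q.G times [G], over 2 times the rate constant to Q2 times [Q]. The constants alone give the fork constant 0.606, which multiplies [G]/[Q], and the chance of Q.G at the fork is r/(1+r), the selectivity at that moment.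
- This reckoning follows ash, and it sets Z aside, since the constant to Z, 1.26 × 10⁻⁵ s⁻¹, is less than the 3.32 × 10⁻⁴ s⁻¹ offered by full [G]. A Q that falls back to L returns to the same fork.
- From above, each Q.G takes one G, so D, the limiting reagent, gives 0.0475 M of G and caps ash at 95.0%.
- D turns to G with a half-life of 0.512 h, shorter than the dosing, but Q.G consumes G as it forms, so for the ceiling alone ash is credited with full [G] throughout, an assumption made in favour of Q.G. Setting the dosing rate 0.00500 M h⁻¹ equal to the two consumptions of Q gives [Q] = 0.00371 M, hence r = 7.76 and a tighter ceiling of 88.6%.
- From below, [Q] is taken at its ceiling, 0.0110 M, where dimerisation by itself consumes the dosing, and [G] is taken as what the final yield leaves. Requiring the yield to equal the chance at that worst fork gives a floor of 53.4%.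
- The forecast names ash, with 66% for ash, 58% for elm, 58% for larch and 37% for maple, holding that “holding Q low against plenty of G favours the product”; its ash figure lies inside this bracket.
- Ash ends at 73.2%, above elm at 59.8%, larch at 58.2% and maple at 30.2%, and inside the bracket. At 10.0 h ash holds [G] at 0.0191 M and Q at 11.4% of the L charged, a fork ratio of 2.03. Maple at 10.0 h holds [G] at 0.0307 M and Q at 1.87%, a fork ratio of 19.9; by 20.0 h its Q.G has gone from 26.6% to 30.2%, while its Q2 stands at 63.3%.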